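(The data come from a simulation with constants of no real substance, noise included.)

Between the last two readings the north flask gained 0.9 percentage points, less than the 3.8 points of the colder south-east run, so the north flask was coming to a stop.

| flask | substrate | free catalyst | temperature | remark | time |
|---|---|---|---|---|---|
| north | 0.25 M | 10 mol% | 0 °C | the very flask that is asked about, followed so far |  |
| south-east | 0.25 M | 10 mol% | −5 °C | run made earlier |  |
| flask | 0.25 M | 10 mol% | 0 °C |  | 2.5 d |

- north (time / h: product / %): 8.00: 24.6; 15.0: 37.3; 25.0: 47.0; 30.0: 50.5; 40.0: 52.7; 50.0: 53.6
- south-east (time / h: product / %): 8.00: 15.5; 15.0: 27.5; 25.0: 38.2; 30.0: 42.0; 40.0: 48.6; 50.0: 52.4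

(scatter of a reading: 0.5 percentage points)

- winter: at 2.5 d add free catalyst, 50.0% of the amount charged, then wait 2.5 d
- midnight: at 2.5 d take out 90% of the product then present, then wait 2.5 d
- dusk: at 2.5 d raise the temperature by 15 K, then wait 2.5 d
- spring: change nothing and wait 2.5 d more

- product, in percent of the substrate first charged, at 2.5 d
- what to do for the largest gain in product; "none" if nothing gains more than 2 percentage points (winter / midnight / dusk / spring / none)
- product present, with what was taken out counted in, in percent of the substrate first charged, after midnight
- product present, with what was taken out counted in, in percent of the substrate first charged, after dusk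

- removed product is counted in
- additions bring no volume worth counting

These readings allowed either a balance or a dying catalyst; I bet on the catalyst and worked with the fraction of substrate left. Suppose substrate falls pseudo-first-order, at a pace proportional to live catalyst, and that catalyst fades exponentially. The logarithm of one over the fraction left then starts climbing by one unit per substrate time, and it stops at the catalyst time divided by the substrate time. I called that stopping value the reach of the charge, read at the last north reading as 0.768. On this supposition, with both times' temperature held, it grows in proportion to the catalyst charged.

The gaps below the reach at 8.00 h and 25.0 h gave a catalyst time of 13.1 h. The substrate time was therefore 17.1 h, so in my reading the catalyst time of the north flask was the shorter of the two. At 2.5 d my reckoning kept 1.04% of the starting pace, so I expected about 53.6%, with little from waiting, removal or heat. For catalyst added at 50.0% of the charge, I reckoned 68.4% product, a gain of 15 points, so I chose winter.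

The forecast gave 54.5% at 2.5 d, chose midnight, and gave 77% after midnight and 41% after dusk: “So I read this as a reversible reaction at equilibrium”.

The flask gave 54.2%. Choice winter gained 15 points, more than any other option; midnight ended at 54.7% and dusk at 54.5%. At 2.50 d, spent catalyst stood at 98.7% of the catalyst charged. Put on the 46% of substrate left in the flask, my reckoning with 50.0% of the reach added leaves 31.3% of the substrate charged.

    substrate + free catalyst ⇌ catalyst intermediate A (K = 3.36 L mol⁻¹, k = 816 L mol⁻¹ h⁻¹, Ea = 39.0 kJ mol⁻¹, ΔH = −22.0 kJ mol⁻¹)
    catalyst intermediate A ⇌ catalyst intermediate B (K = 1.20, k = 1.55 h⁻¹, Ea = 91.0 kJ mol⁻¹, ΔH = −13.0 kJ mol⁻¹)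
    catalyst intermediate B → free catalyst + product (k = 3.42 h⁻¹, Ea = 73.0 kJ mol⁻¹)
    free catalyst → spent catalyst (k = 0.116 h⁻¹, Ea = 85.0 kJ mol⁻¹)
    (constants at 0 °C)

With 4 mol% of free catalyst, my reach scales to 0.307, which gives an estimate of 26.4% product. The computed neighbour flask gave 26.9%.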